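Charge 20 mM of E with 1.00 equiv of G in a closed, stirred, isothermal flask and hold it for 30 min. Two earlier runs stand beside it.

| flask | E | G | remark | time |
|---|---|---|---|---|
| Sunday's | 13 mM | 1 equiv | run made earlier |  |
| Monday's | 30 mM | 1 equiv | run made earlier |  |
| flask | 20 mM | 1.00 equiv |  | 30 min |

| run | time / min | Z / % | L / % |
|---|---|---|---|
| Sunday's | 8.00 | 76.3 | 21.6 |
| Sunday's | 15.0 | 77.2 | 22.1 |
| Sunday's | 25.0 | 76.9 | 22.1 |
| Sunday's | 30.0 | 77.2 | 20.7 |
| Monday's | 8.00 | 62.0 | 34.9 |
| Monday's | 15.0 | 61.0 | 35.7 |
| Monday's | 25.0 | 61.7 | 35.0 |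
| Monday's | 30.0 | 61.7 | 34.9 |

(standard deviation of a reading: 0.5 percentage points)

* ratio of Z to L at 1.2 s
* ratio of Z to L at 40 s
* ratio of Z to L at 30 min
* which of Z and L there is more of at 30 min



Take Z/L from the summed readings of each run, since they show no trend: 3.56 for Sunday's run and 1.75 for Monday's. Now note the mismatch: the charge rises by a factor of 2.31, but the ratio falls by 2.03.

Clear it by solving both ends. Suppose that at each moment the rate of Z over the rate of L is K/c(G); both runs stand at 1 equiv, so they do not separate c(G) from c(E). At the start that ratio is K over the charge. As c(G) falls it climbs, and summing it over the run with c(E) and c(G) falling together gives, to first order, a line in the reciprocal charge for the finished ratio: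

Z/L = 2 K / c(E charged) + b

Put both runs through it. This gives 20.7 mM for the crossover concentration, the c(G) at which Z and L form equally fast, and b = 0.375. In this line the term b does not scale with the charge, which is how the fall in the read ratio stays smaller than the rise in charge.

For this flask, my reckoning starts near 1.03 and finishes at 2.44, so Z leads. The readings begin at 8.00 min, so they give no clock for the ratios asked at 1.2 s and 40 s.

For 1.2 s, 40 s and 30 min the forecast gives 1.2, 2.2 and 2.45, with Z ahead, on the suggestion from the runs that “the L path is one order higher than the Z path”.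

At those times the flask gives 0.540, 1.88 and 2.48, with Z ahead at 70.0% against 28.2% of L.

    E ⇌ J (K = 2.50, k = 0.0280 s⁻¹)
    E + G → L (k = 1.20 L mol⁻¹ s⁻¹)
    G + J → Z (k = 58.0 L mol⁻¹ s⁻¹)
    E + L → X (k = 0.0850 L mol⁻¹ s⁻¹)
    E → Q (k = 2.40 × 10⁻⁵ s⁻¹)

The finish of this flask stands near the line's 2.44, while its ratio at 1.2 s lies below K over the charged c(G), and Z draws level with L at 0.0738 min. Run the same line for the neighbour flask with 34 mM of E at the same equivalents: it gives 1.59. That neighbour flask ends with L at 37.6% and Z at 59.0%, a ratio of 1.57.

All runs stem from a simulated flask with made-up constants; noise was put on by code.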